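**Plan**
- Retrosynthetic cuts, in order: (i) the C1' carbinol back to a ketone and the aryl C5–C1' bond (aryllithium plus an (S)-lactate Weinreb amide); (ii) the C3 methyl back to a C3 methyl ester; (iii) the C3–C3a bond of the dihydrofuran ring, which restores the C4–C4a bond of a flavanone; (iv) the C2–aryl bond (conjugate addition to a chromone).
- Forward: ring A is bought as an acetophenone and brominated; the six-membered pyranone ring is closed (chromone); ring B is added at C2; the pyranone ring is contracted to the five-membered ring with C4 extruded as an ester; the ester is reduced to the C3 methyl; the side chain is joined last at C5.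
- Enabling feature: C3 of the five-membered ring O1–C2–C3–C3a–C7a carries the fused arene carbon C3a and exactly one exocyclic carbon (the methyl). This is the pattern left when C4a of a chroman-4-one ring O1–C2–C3–C4–C4a–C8a shifts from C4 to C3; C4a is ortho to the ring oxygen and migrates readily, and C3 is an enolizable CH2 beside the stereogenic C2.
- Stereochemistry: C2 (S) is set by catalytic asymmetric conjugate addition; C3 is relayed from C2 in the ring contraction (2,3-trans); C2' (S) is bought as ethyl (S)-lactate; C1' (R) is relayed from C2' by chelation-controlled reduction (erythro diol).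

Key step: step 4

Remark: atom numbers follow chroman-4-one numbering (O1, C2, C3, C4, C4a to C8a) before the key step and 2,3-dihydrobenzofuran numbering (O1, C2, C3, C3a to C7a) after it; C1' and C2' are the side-chain carbinol carbons.
Assumption: the (R)-configured pyridine-oxazoline ligand is taken as the one that delivers the (2S)-flavanone, by analogy with the facial preference of this catalyst on cyclic enones; otherwise only the ligand enantiomer changes.

**Route**

Step 1
Reactants: 1 1-(2-hydroxy-3-methoxyphenyl)ethan-1-one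
Product: 2 1-(5-bromo-2-hydroxy-3-methoxyphenyl)ethan-1-one
Conditions: NBS (1.05 equiv), MeCN, 0 °C to rt
Reagents that add atoms: N-bromosuccinimide, O=C1CCC(=O)N1Br
Why: Electrophilic aromatic bromination should go para to the phenol OH (meta to the acetyl group), the only strongly activated open position, as in the bromination of o-vanillin-type phenols.

Step 2
Reactants: 2 1-(5-bromo-2-hydroxy-3-methoxyphenyl)ethan-1-one
Product: 4 6-bromo-8-methoxy-4H-chromen-4-one, via enaminone 3 (not isolated)
Conditions: Me2NCH(OMe)2, toluene, 100 °C; concentrate; then conc. HCl, CH2Cl2, 40 °C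
Reagents that add atoms: N,N-dimethylformamide dimethyl acetal, COC(OC)N(C)C
Why: Enaminone formation at the acetyl methyl group followed by acid-mediated addition of the phenol OH and loss of dimethylamine is the standard enaminone route to 3-unsubstituted chromones.

Step 3
Reactants: 4 6-bromo-8-methoxy-4H-chromen-4-one; 5 (3,4-dimethoxyphenyl)boronic acid (2 equiv)
Product: 6 (2S)-6-bromo-2-(3,4-dimethoxyphenyl)-8-methoxy-2,3-dihydro-4H-chromen-4-one
Conditions: Pd(OCOCF3)2 (5 mol %), (R)-4-tert-butyl-2-(pyridin-2-yl)-4,5-dihydrooxazole (6 mol %), NH4PF6 (30 mol %), H2O (5 equiv), ClCH2CH2Cl, 60 °C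
Reagents that add atoms: none
Why: Asymmetric conjugate addition of an arylboronic acid to a chromone under cationic divalent palladium and pyridine-oxazoline catalysis (aryl transfer to C2, then protonolysis of the palladium enolate) should set C2 as S, the tert-butyl group of the ligand differentiating the enone faces; the cycle stays at divalent palladium, so the aryl bromide should survive.

Step 4
Reactants: 6 (2S)-6-bromo-2-(3,4-dimethoxyphenyl)-8-methoxy-2,3-dihydro-4H-chromen-4-one
Product: 9 methyl (2S,3S)-5-bromo-2-(3,4-dimethoxyphenyl)-7-methoxy-2,3-dihydro-1-benzofuran-3-carboxylate, via enol ether 7 (not isolated), via iodanyl ketal 8 (not isolated)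
Conditions: PhI(OAc)2 (1.2 equiv), H2SO4 (cat.), HC(OMe)3, 0 °C to rt
Reagents that add atoms: trimethyl orthoformate, COC(OC)OC
Why: Acid and HC(OMe)3 convert ketone 6 into enol ether 7, PhI(OAc)2 attacks C3 of 7 on the face anti to the pseudo-equatorial C2 aryl group while methanol adds at C4 to give the 3-iodanyl ketal 8, and reductive loss of PhI from C3 then triggers a 1,2-shift of the ring A carbon C4a from C4 to C3, the dimethoxycarbenium ion left at the extruded C4 being demethylated by acetate to the methyl ester. The closest known reaction type is the oxidative 1,2-aryl migration of aryl ketones with trivalent iodine (or thallium trinitrate) in trimethyl orthoformate, established for flavanones as a ring contraction to methyl trans-2-aryl-2,3-dihydrobenzofuran-3-carboxylates. The five-membered ring O1–C2–C3–C3a–C7a is closed not by an end-to-end cyclization but by this 1,2-aryl shift through a three-membered phenonium-type bridge, which makes C3–C3a while C4–C4a breaks (six-membered to five-membered ring). The new stereocenter C3 is controlled by C2: in the trans-diequatorial iodane the C3–I bond is antiperiplanar to C4–C4a, migration proceeds with inversion at C3, and the ester carbon ends up trans to the aryl group, which is also the thermodynamically preferred arrangement. The step needs migration of C4a in preference to a shift of the electron-rich C2 aryl group (isoflavone) or loss of the C3 proton (flavone); the antiperiplanar alignment of C4–C4a, the two cation-stabilizing methoxy groups on C4 and the ortho ring oxygen that raises the migratory aptitude of C4a should secure it, and no bond to C2 is broken, so its configuration is carried through.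

Step 5
Reactants: 9 methyl (2S,3S)-5-bromo-2-(3,4-dimethoxyphenyl)-7-methoxy-2,3-dihydro-1-benzofuran-3-carboxylate
Product: 10 [(2S,3R)-5-bromo-2-(3,4-dimethoxyphenyl)-7-methoxy-2,3-dihydro-1-benzofuran-3-yl]methanol
Conditions: i-Bu2AlH (2.5 equiv), CH2Cl2, −78 to 0 °C; aq. KNaC4H4O6 (potassium sodium tartrate)
Reagents that add atoms: none
Why: Hydride reduction of the ester to the primary alcohol with a Lewis-acidic, weakly basic aluminium hydride should spare the aryl bromide and avoid base-induced opening of the ring; the descriptor at C3 changes only through priorities.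

Step 6
Reactants: 10 [(2S,3R)-5-bromo-2-(3,4-dimethoxyphenyl)-7-methoxy-2,3-dihydro-1-benzofuran-3-yl]methanol
Product: 11 [(2S,3R)-5-bromo-2-(3,4-dimethoxyphenyl)-7-methoxy-2,3-dihydro-1-benzofuran-3-yl]methyl 4-methylbenzenesulfonate
Conditions: TsCl, Et3N, DMAP (cat.), CH2Cl2, 0 °C to rt
Reagents that add atoms: p-toluenesulfonyl chloride, Cc1ccc(S(=O)(=O)Cl)cc1
Why: Sulfonylation of an unhindered primary alcohol activates the exocyclic carbon for hydride displacement without touching either stereocenter.

Step 7
Reactants: 11 [(2S,3R)-5-bromo-2-(3,4-dimethoxyphenyl)-7-methoxy-2,3-dihydro-1-benzofuran-3-yl]methyl 4-methylbenzenesulfonate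
Product: 12 (2S,3S)-5-bromo-2-(3,4-dimethoxyphenyl)-7-methoxy-3-methyl-2,3-dihydro-1-benzofuran
Conditions: LiEt3BH (2.5 equiv), THF, 0 °C to rt
Reagents that add atoms: none
Why: SN2 displacement of a primary tosylate by a strongly nucleophilic, weakly basic borohydride gives the methyl group and should favour substitution over elimination toward C3 while leaving the aryl bromide and methyl ethers intact.

Step 8
Reactants: 13 ethyl (2S)-2-hydroxypropanoate (ethyl (S)-lactate)
Product: 14 ethyl (2S)-2-[(tert-butyldimethylsilyl)oxy]propanoate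
Conditions: TBSCl, imidazole, DMF, 0 °C to rt
Reagents that add atoms: tert-butyldimethylsilyl chloride, CC(C)(C)[Si](C)(C)Cl
Why: Standard silylation of the secondary alcohol masks the hydroxyl proton for the organometallic steps without affecting the lactate stereocenter.

Step 9
Reactants: 14 ethyl (2S)-2-[(tert-butyldimethylsilyl)oxy]propanoate
Product: 15 (2S)-2-[(tert-butyldimethylsilyl)oxy]-N-methoxy-N-methylpropanamide
Conditions: MeNH(OMe)·HCl (1.5 equiv), i-PrMgCl (3.0 equiv), THF, −20 to 0 °C
Reagents that add atoms: N,O-dimethylhydroxylamine hydrochloride, CNOC.Cl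
Why: Aminolysis of the ester by the magnesium amide of N,O-dimethylhydroxylamine (Weinreb amide formation) is fast at low temperature and should not epimerize the α-silyloxy center.

Step 10
Reactants: 12 (2S,3S)-5-bromo-2-(3,4-dimethoxyphenyl)-7-methoxy-3-methyl-2,3-dihydro-1-benzofuran; 15 (2S)-2-[(tert-butyldimethylsilyl)oxy]-N-methoxy-N-methylpropanamide (1.3 equiv)
Product: 17 (2S)-2-[(tert-butyldimethylsilyl)oxy]-1-[(2S,3S)-2-(3,4-dimethoxyphenyl)-7-methoxy-3-methyl-2,3-dihydro-1-benzofuran-5-yl]propan-1-one, via aryllithium 16 (not isolated)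
Conditions: n-BuLi (1.05 equiv), THF, −78 °C; then 15, −78 to −20 °C; aq. NH4Cl
Reagents that add atoms: none
Why: Bromine–lithium exchange at −78 °C is much faster than benzylic deprotonation, and acylation of the aryllithium by the Weinreb amide stops at the ketone through the chelated tetrahedral intermediate, so the C5–C1' bond forms with C2' unchanged.

Step 11
Reactants: 17 (2S)-2-[(tert-butyldimethylsilyl)oxy]-1-[(2S,3S)-2-(3,4-dimethoxyphenyl)-7-methoxy-3-methyl-2,3-dihydro-1-benzofuran-5-yl]propan-1-one
Product: 18 (2S)-1-[(2S,3S)-2-(3,4-dimethoxyphenyl)-7-methoxy-3-methyl-2,3-dihydro-1-benzofuran-5-yl]-2-hydroxypropan-1-one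
Conditions: HF·pyridine, pyridine, THF, 0 °C to rt
Reagents that add atoms: none
Why: Buffered fluoride cleavage of the silyl ether is non-basic, so the α-hydroxy ketone should form without epimerization at C2' or acyloin isomerization, and it frees the hydroxyl group needed for chelation.

Step 12
Reactants: 18 (2S)-1-[(2S,3S)-2-(3,4-dimethoxyphenyl)-7-methoxy-3-methyl-2,3-dihydro-1-benzofuran-5-yl]-2-hydroxypropan-1-one
Product: 19 (1R,2S)-1-[(2S,3S)-2-(3,4-dimethoxyphenyl)-7-methoxy-3-methyl-2,3-dihydro-1-benzofuran-5-yl]propane-1,2-diol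
Conditions: Zn(BH4)2, Et2O–CH2Cl2, −20 to 0 °C
Reagents that add atoms: none
Why: Chelation-controlled reduction of an α-hydroxy ketone: zinc bridges the carbonyl and hydroxyl oxygens and hydride attacks the face of the five-membered chelate opposite the C2' methyl group, which should give the anti (erythro) diol and set C1' as R under control of C2'.

**Compound list**
1 | 1-(2-hydroxy-3-methoxyphenyl)ethan-1-one | CC(=O)c1cccc(OC)c1O | starting material
2 | 1-(5-bromo-2-hydroxy-3-methoxyphenyl)ethan-1-one | CC(=O)c1cc(Br)cc(OC)c1O | intermediate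
3 | (E)-1-(5-bromo-2-hydroxy-3-methoxyphenyl)-3-(dimethylamino)prop-2-en-1-one | CN(C)/C=C/C(=O)c1cc(Br)cc(OC)c1O | intermediate (not isolated)
4 | 6-bromo-8-methoxy-4H-chromen-4-one | O=c1ccoc2c(OC)cc(Br)cc12 | intermediate
5 | (3,4-dimethoxyphenyl)boronic acid | COc1ccc(B(O)O)cc1OC | starting material
6 | (2S)-6-bromo-2-(3,4-dimethoxyphenyl)-8-methoxy-2,3-dihydro-4H-chromen-4-one | COc1ccc([C@H]2Oc3c(OC)cc(Br)cc3C(=O)C2)cc1OC | intermediate
7 | (2S)-6-bromo-2-(3,4-dimethoxyphenyl)-4,8-dimethoxy-2H-chromene | COc1ccc([C@H]2Oc3c(OC)cc(Br)cc3C(OC)=C2)cc1OC | intermediate (not isolated)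
8 | (2R,3R)-3-[acetoxy(phenyl)-λ3-iodanyl]-6-bromo-2-(3,4-dimethoxyphenyl)-4,4,8-trimethoxychromane (iodane trans to the C2 aryl group) | COc1ccc([C@H]2Oc3c(OC)cc(Br)cc3C(OC)(OC)[C@@H]2I(OC(C)=O)c2ccccc2)cc1OC | intermediate (not isolated)
9 | methyl (2S,3S)-5-bromo-2-(3,4-dimethoxyphenyl)-7-methoxy-2,3-dihydro-1-benzofuran-3-carboxylate (2,3-trans) | COc1ccc([C@H]2Oc3c(OC)cc(Br)cc3[C@@H]2C(=O)OC)cc1OC | intermediate
10 | [(2S,3R)-5-bromo-2-(3,4-dimethoxyphenyl)-7-methoxy-2,3-dihydro-1-benzofuran-3-yl]methanol | COc1ccc([C@H]2Oc3c(OC)cc(Br)cc3[C@@H]2CO)cc1OC | intermediate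
11 | [(2S,3R)-5-bromo-2-(3,4-dimethoxyphenyl)-7-methoxy-2,3-dihydro-1-benzofuran-3-yl]methyl 4-methylbenzenesulfonate | COc1ccc([C@H]2Oc3c(OC)cc(Br)cc3[C@@H]2COS(=O)(=O)c2ccc(C)cc2)cc1OC | intermediate
12 | (2S,3S)-5-bromo-2-(3,4-dimethoxyphenyl)-7-methoxy-3-methyl-2,3-dihydro-1-benzofuran | COc1ccc([C@H]2Oc3c(OC)cc(Br)cc3[C@@H]2C)cc1OC | intermediate
13 | ethyl (2S)-2-hydroxypropanoate (ethyl (S)-lactate) | CCOC(=O)[C@H](C)O | starting material
14 | ethyl (2S)-2-[(tert-butyldimethylsilyl)oxy]propanoate | CCOC(=O)[C@H](C)O[Si](C)(C)C(C)(C)C | intermediate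
15 | (2S)-2-[(tert-butyldimethylsilyl)oxy]-N-methoxy-N-methylpropanamide | CON(C)C(=O)[C@H](C)O[Si](C)(C)C(C)(C)C | intermediate
16 | [(2S,3S)-2-(3,4-dimethoxyphenyl)-7-methoxy-3-methyl-2,3-dihydro-1-benzofuran-5-yl]lithium | COc1ccc([C@H]2Oc3c(OC)cc([Li])cc3[C@@H]2C)cc1OC | intermediate (not isolated)
17 | (2S)-2-[(tert-butyldimethylsilyl)oxy]-1-[(2S,3S)-2-(3,4-dimethoxyphenyl)-7-methoxy-3-methyl-2,3-dihydro-1-benzofuran-5-yl]propan-1-one | COc1ccc([C@H]2Oc3c(OC)cc(C(=O)[C@H](C)O[Si](C)(C)C(C)(C)C)cc3[C@@H]2C)cc1OC | intermediate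
18 | (2S)-1-[(2S,3S)-2-(3,4-dimethoxyphenyl)-7-methoxy-3-methyl-2,3-dihydro-1-benzofuran-5-yl]-2-hydroxypropan-1-one | COc1ccc([C@H]2Oc3c(OC)cc(C(=O)[C@H](C)O)cc3[C@@H]2C)cc1OC | intermediate
19 | (1R,2S)-1-[(2S,3S)-2-(3,4-dimethoxyphenyl)-7-methoxy-3-methyl-2,3-dihydro-1-benzofuran-5-yl]propane-1,2-diol | COc1ccc([C@H]2Oc3c(OC)cc([C@@H](O)[C@H](C)O)cc3[C@@H]2C)cc1OC | target

**Step count**
Total steps: 12. Longest linear sequence: 10 (steps 1 to 7, then 10 to 12); steps 8 and 9 form the two-step side branch.

**Steps most likely to fail**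

1. Step 4. A 1,2-shift of the electron-rich C2 aryl group or dehydrogenation across C2–C3 may compete with the shift of C4a. Acid-mediated ionization of the C2–O bond, which is benzylic to the dimethoxyphenyl ring, may also erode the enantiomeric purity. The fallback keeps the ring contraction but drives it through a carbene instead of an iodane (Wolff rearrangement) under non-acidic conditions. It sets out from 6: enolization with LiN(SiMe3)2 in THF at −78 °C and trapping with CF3CO2CH2CF3 should give (2S)-6-bromo-2-(3,4-dimethoxyphenyl)-8-methoxy-3-(trifluoroacetyl)chroman-4-one F1. Detrifluoroacetylative diazo transfer (MsN3, Et3N, MeCN) should then give (2R)-6-bromo-3-diazo-2-(3,4-dimethoxyphenyl)-8-methoxychroman-4-one F2. Irradiation (above 300 nm) in MeOH should move the same ring A carbon to the carbene carbon, and methanol should trap the ketene as a mixture of 9 and methyl (2S,3R)-5-bromo-2-(3,4-dimethoxyphenyl)-7-methoxy-2,3-dihydro-1-benzofuran-3-carboxylate F3, the cis epimer. Brief treatment with NaOMe in MeOH should equilibrate F3 to the trans ester, and the route is rejoined at 9.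

2. Step 3. Facial selectivity may be insufficient with this 8-methoxy chromone, the electron-rich boronic acid may protodeboronate, or adventitious zerovalent palladium may insert into the C–Br bond. The fallback replaces catalytic C–C bond formation by ring closure plus kinetic resolution. It sets out from 2: Claisen–Schmidt condensation with 3,4-dimethoxybenzaldehyde (KOH, EtOH, rt) should give (E)-1-(5-bromo-2-hydroxy-3-methoxyphenyl)-3-(3,4-dimethoxyphenyl)prop-2-en-1-one F4. Intramolecular oxa-Michael closure (NaOAc, EtOH, reflux) should give racemic 6-bromo-2-(3,4-dimethoxyphenyl)-8-methoxychroman-4-one F5. Asymmetric transfer hydrogenation with RuCl(p-cymene)[(R,R)-TsDPEN] in HCO2H/Et3N, stopped near half conversion, is expected to reduce the (2R)-ketone faster to (2R,4R)-6-bromo-2-(3,4-dimethoxyphenyl)-8-methoxychroman-4-ol F6. The unreacted (2S)-ketone is separated by chromatography, and the route is rejoined at 6.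

3. Step 12. Incomplete chelation (hydride delivery through an open transition state) would lower the facial selectivity at C1' and give some threo diol. The fallback replaces substrate control by reagent control on the silyl ether. It sets out from 17: reduction with (R)-2-methyl-CBS-oxazaborolidine and BH3·SMe2 in THF is expected, with the aryl group as the large substituent, to give (1R,2S)-2-[(tert-butyldimethylsilyl)oxy]-1-[(2S,3S)-2-(3,4-dimethoxyphenyl)-7-methoxy-3-methyl-2,3-dihydro-1-benzofuran-5-yl]propan-1-ol F7. Desilylation with Bu4NF in THF should then give the diol, and the route is rejoined at 19.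

**Further compounds**
F1 | step 4 | (2S)-6-bromo-2-(3,4-dimethoxyphenyl)-8-methoxy-3-(trifluoroacetyl)chroman-4-one | COc1ccc([C@H]2Oc3c(OC)cc(Br)cc3C(=O)C2C(=O)C(F)(F)F)cc1OC
F2 | step 4 | (2R)-6-bromo-3-diazo-2-(3,4-dimethoxyphenyl)-8-methoxychroman-4-one | COc1ccc([C@H]2Oc3c(OC)cc(Br)cc3C(=O)C2=[N+]=[N-])cc1OC
F3 | step 4 | methyl (2S,3R)-5-bromo-2-(3,4-dimethoxyphenyl)-7-methoxy-2,3-dihydro-1-benzofuran-3-carboxylate (2,3-cis) | COc1ccc([C@H]2Oc3c(OC)cc(Br)cc3[C@H]2C(=O)OC)cc1OC
F4 | step 3 | (E)-1-(5-bromo-2-hydroxy-3-methoxyphenyl)-3-(3,4-dimethoxyphenyl)prop-2-en-1-one | COc1ccc(/C=C/C(=O)c2cc(Br)cc(OC)c2O)cc1OC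
F5 | step 3 | racemic 6-bromo-2-(3,4-dimethoxyphenyl)-8-methoxychroman-4-one | COc1ccc(C2Oc3c(OC)cc(Br)cc3C(=O)C2)cc1OC
F6 | step 3 | (2R,4R)-6-bromo-2-(3,4-dimethoxyphenyl)-8-methoxychroman-4-ol | COc1ccc([C@@H]2Oc3c(OC)cc(Br)cc3[C@H](O)C2)cc1OC
F7 | step 12 | (1R,2S)-2-[(tert-butyldimethylsilyl)oxy]-1-[(2S,3S)-2-(3,4-dimethoxyphenyl)-7-methoxy-3-methyl-2,3-dihydro-1-benzofuran-5-yl]propan-1-ol | COc1ccc([C@H]2Oc3c(OC)cc([C@@H](O)[C@H](C)O[Si](C)(C)C(C)(C)C)cc3[C@@H]2C)cc1OC
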